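A small charge of protic impurity, 7.40 mM against 37 mM of starting material, stood in the flask I was asked about, and I wanted to know what it cost in target.

| setting | Sunday's | Thursday's | Saturday's | flask |
|---|---|---|---|---|
| starting material | 25 mM | 56 mM | 37 mM | 37 mM |
| reagent in the second phase | 44.4 mM | 44.4 mM | 44.4 mM | 44.4 mM |
| protic impurity | 7.4 mM | 7.4 mM | 11 mM | 7.40 mM |
| remark | run made earlier | run made earlier | run made earlier |  |
| time |  |  |  | 15 min |
| volume of the second phase over the first |  |  |  | 0.50 |

| run | time / min | target / % |
|---|---|---|
| Sunday's | 1.33 | 9 |
| Sunday's | 2.50 | 10 |
| Sunday's | 5.00 | 22 |
| Sunday's | 10.0 | 35 |
| Sunday's | 20.0 | 49 |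
| Thursday's | 1.50 | 7 |
| Thursday's | 5.00 | 19 |
| Thursday's | 8.00 | 29 |
| Thursday's | 12.0 | 35 |
| Thursday's | 20.0 | 44 |
| Saturday's | 1.50 | 9 |
| Saturday's | 5.00 | 19 |
| Saturday's | 8.00 | 26 |
| Saturday's | 12.0 | 32 |
| Saturday's | 20.0 | 42 |

(scatter of a reading: 1.5 percentage points)

- in the second phase: reagent in the second phase; everything else is in the first
- charges count per volume of the first phase; a concentration in a rate is the amount of a species over the volume of its own phase; every rate counts per litre of the first phase
- the numbers in the tables scatter with a standard deviation of 1.5 percentage points
- the earlier runs hold the two phases in the same ratio of volumes as the flask asked about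

- spring: doubling the transfer coefficient of the reagent in the second phase, all else as stated
- midnight: doubling the amount of reagent in the second phase, all else as stated

1. target at 15 min, in percent of the starting material charged
2. the change that raises the amount of target at 15 min, in percent of the starting material charged most ("none" if none brings more than 2 percentage points) (spring / midnight / none)
3. amount of target at 15 min, in percent of the starting material charged, after spring

I took the settings in turn. Starting material came first. Had transfer of the reagent set the pace, the amount of target made would not depend on c(starting material), so Thursday's percent at 20.0 min would have been about 21.9%. It read 44%, well above that. Against Sunday's 49%, the percent scales with the charge to the power −0.133, which makes the order in starting material 0.867, a reading close to pseudo-first-order.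

The protic impurity comes next. By hand, it should lower the target as it rises. Scaled to 37 mM, Sunday's reading at 20.0 min gives 46.5% at 7.4 mM of impurity, while Saturday's run, with 11 mM, read 42% at that time. That gives 0.257, the impurity exponent: the minus slope of ln(percent target at a fixed time) against ln c(protic impurity). It is a reading, and it carries the scatter of its yields.

Sunday's, Thursday's and Saturday's runs held one reagent charge, 44.4 mM, so they gave me no reading of it or of its transfer. With the order at 0.867, nearer one than zero, I expected little from faster transfer and chose doubling the charge.

Saturday's run, interpolated to 15 min, gives 35.8%, and the exponent, read at 20.0 min, carries that to my estimate of 39.6% for the flask.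

The forecast gave 40%, chose midnight and put spring at 42%, on the ground that “Doubling the reagent nearly doubles the rate and avoids depletion”.

The flask gave 42.1%. Midnight added 23 percentage points, spring added 0.97 points and reached 43.0%, so the forecast's answers held. For its 40% to be wrong, a run would have to put the flask's answer elsewhere; that answer has moved by 5 points at a reagent charge of 37.6 mM or 51.9 mM.

    reagent in the reaction phase ⇌ reagent in the second phase, rate k1*([reagent in the reaction phase] - [reagent in the second phase]/K1) per volume of the first phase (partition coefficient = 96.0, kL = 0.340 /s)
    starting material + reagent in the reaction phase → target (k = 1.20 /M/s)
    starting material + protic impurity → quenched substrate (k = 0.160 /M/s)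
    reagent in the reaction phase → decomposed reagent (k = 0.00290 /s)

The neighbouring flask held 19 mM of protic impurity, 0.514 equiv to the starting material, with the other charges and the time as in the flask. Carrying the flask's 42.1% with the exponent 0.257 gave 33.0% for it, and the neighbouring flask gave 32.6%. At 15.0 min its starting material stood at 21.2% against the flask's 38.8%, and its quenched substrate reached 46.1% against the flask's 19.1%.

The readings were generated by integration with made-up constants, noise included.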